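**Retrosynthetic overview**
- Endgame: one acid hydrolysis removes a TBS ether and a dioxolane. Both furan-2,5-dione rings (ring A with CH2OH, ring B with the 2-oxohexyl chain) travel through the route as 3,4-disubstituted furans and are raised to the anhydride level together (singlet oxygen, then Dess–Martin oxidation).
- Key disconnection: the bond from the stereogenic CH (bearing pentyl and CH2–ring A) to the ring-B carbon. It is made by oxidative union of two carbon nucleophiles, a chiral secondary alkyl pinacol boronate (ring-A half) and a 3-furyllithium (ring-B half). Both sit on one boron atom as a temporary tether; NBS triggers a 1,2-metallate shift, then boron and bromide leave.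
- Enabling feature: ring B is O1–C2(=O)–C3=C4–C5(=O), a furan oxidised at C2 and C5. At the furan level the ring carbon bonded to the stereocentre can carry Li or B. Its neighbouring ring C–H next to O1 (the later C=O carbon) is the nucleophilic α-position that accepts Br+, which makes the boron-bearing carbon a migration terminus.
- The only stereocentre is set beforehand by (−)-sparteine-mediated lithiation–borylation of hexyl 2,4,6-triisopropylbenzoate with a furylmethyl boronate made from 3,4-bis(hydroxymethyl)furan. The ring-B half comes from 3,4-dibromofuran and 1,2-epoxyhexane.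
- Ring order: no ring is built. Both five-membered rings are bought as furans, ring B is attached in the key step, and rings A and B then become anhydrides simultaneously.

Key step: step 9

Assumption: the hydroxymethyl anhydride as drawn is taken as the stable, isolable form of the target (not its butenolide-acid isomer), because dialkylmaleic acids close to the anhydride spontaneously.

Step 1
Reactants: 1 3,4-bis(hydroxymethyl)furan
Product: 3 [4-({[tert-butyl(dimethyl)silyl]oxy}methyl)furan-3-yl]methanol, via monosodium alkoxide 2 (not isolated)
Conditions: NaH (1 equiv), THF, 0 °C to rt; then TBSCl (1 equiv), rt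
Reagents that add atoms: tert-butyldimethylsilyl chloride (TBSCl), CC(C)(C)[Si](C)(C)Cl
Why: Monosilylation of a symmetrical diol through its sparingly soluble monosodium alkoxide (O-silylation) should favour the mono-ether, either hydroxyl gives the same product, and no stereocentre is formed.

Step 2
Reactants: 3 [4-({[tert-butyl(dimethyl)silyl]oxy}methyl)furan-3-yl]methanol
Product: 4 {[4-(bromomethyl)furan-3-yl]methoxy}(tert-butyl)dimethylsilane
Conditions: CBr4, PPh3, CH2Cl2, 0 °C; used promptly
Reagents that add atoms: carbon tetrabromide, BrC(Br)(Br)Br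
Why: In the Appel reaction the primary furylmethyl alcohol is activated as an alkoxyphosphonium ion and displaced by bromide under near-neutral conditions that the TBS ether and the furan tolerate.

Step 3
Reactants: 4 {[4-(bromomethyl)furan-3-yl]methoxy}(tert-butyl)dimethylsilane
Product: 5 2-{[4-({[tert-butyl(dimethyl)silyl]oxy}methyl)furan-3-yl]methyl}-4,4,5,5-tetramethyl-1,3,2-dioxaborolane
Conditions: B2pin2, CuI (cat.), PPh3 (cat.), LiOMe, DMF, rt
Reagents that add atoms: bis(pinacolato)diboron, CC1(C)OB(OC1(C)C)B1OC(C)(C)C(C)(C)O1
Why: In this copper-catalysed Miyaura-type borylation of a primary benzylic-type bromide, a boryl-copper species made from B2pin2 and methoxide replaces the C–Br bond at room temperature without touching the silyl ether.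

Step 4
Reactants: 6 2,4,6-triisopropylbenzoic acid; 7 1-bromohexane
Product: 9 hexyl 2,4,6-triisopropylbenzoate, via potassium carboxylate 8 (not isolated)
Conditions: K2CO3, DMF, 60 °C
Reagents that add atoms: none
Why: SN2 O-alkylation of the carboxylate forms the ester at the unhindered primary carbon and so avoids acyl substitution at the shielded carbonyl group.

Step 5
Reactants: 9 hexyl 2,4,6-triisopropylbenzoate; 5 2-{[4-({[tert-butyl(dimethyl)silyl]oxy}methyl)furan-3-yl]methyl}-4,4,5,5-tetramethyl-1,3,2-dioxaborolane
Product: 12 (R)-2-[1-(4-{[(tert-butyldimethylsilyl)oxy]methyl}furan-3-yl)heptan-2-yl]-4,4,5,5-tetramethyl-1,3,2-dioxaborolane, via lithiated benzoate 10 (not isolated), via boronate complex 11 (not isolated)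
Conditions: s-BuLi, (−)-sparteine, Et2O, −78 °C; then 5, −78 °C; then reflux
Reagents that add atoms: none
Why: In this sparteine-mediated asymmetric lithiation–borylation (a reagent-controlled Matteson-type homologation), s-BuLi/(−)-sparteine removes the pro-S α-proton of 9 to give configurationally stable (S)-10, boron of 5 is captured with retention to give 11, and the furylmethyl group migrates antiperiplanar to the departing benzoate with inversion, which should set the (R) centre of 12.

Step 6
Reactants: 13 3,4-dibromofuran; 14 1,2-epoxyhexane (racemic)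
Product: 16 1-(4-bromofuran-3-yl)hexan-2-ol (racemic), via 4-bromofuran-3-yllithium 15 (not isolated)
Conditions: n-BuLi (1 equiv), Et2O, −78 °C; then 14, BF3·OEt2, −78 °C
Reagents that add atoms: none
Why: Selective single bromine–lithium exchange followed by BF3-promoted SN2 opening of the terminal epoxide at its CH2 end gives the homobenzylic-type alcohol, whose carbinol centre arises as a racemate and is erased in step 7.

Step 7
Reactants: 16 1-(4-bromofuran-3-yl)hexan-2-ol
Product: 17 1-(4-bromofuran-3-yl)hexan-2-one
Conditions: Dess–Martin periodinane, CH2Cl2, rt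
Reagents that add atoms: none
Why: Dess–Martin oxidation converts the secondary alcohol to the ketone under mild non-basic conditions that leave the bromofuran intact.

Step 8
Reactants: 17 1-(4-bromofuran-3-yl)hexan-2-one
Product: 18 2-[(4-bromofuran-3-yl)methyl]-2-butyl-1,3-dioxolane
Conditions: ethylene glycol, PPTS (cat.), benzene, reflux (Dean–Stark)
Reagents that add atoms: ethylene glycol, OCCO
Why: Acid-catalysed ketalisation with azeotropic removal of water masks the ketone and the acidity of its flanking CH2 against the organolithium chemistry of step 9.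

Step 9
Reactants: 18 2-[(4-bromofuran-3-yl)methyl]-2-butyl-1,3-dioxolane; 12 (R)-2-[1-(4-{[(tert-butyldimethylsilyl)oxy]methyl}furan-3-yl)heptan-2-yl]-4,4,5,5-tetramethyl-1,3,2-dioxaborolane
Product: 22 tert-butyl({4-[(2R)-2-{4-[(2-butyl-1,3-dioxolan-2-yl)methyl]furan-3-yl}heptyl]furan-3-yl}methoxy)dimethylsilane, via furyllithium 19 (not isolated), via lithium boronate 20 (not isolated), via bromodihydrofuran boronic ester 21 (not isolated)
Conditions: n-BuLi, THF, −78 °C; then 12, −78 °C; then NBS (equimolar to 19), THF, −78 °C to rt
Reagents that add atoms: none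
Why: Bromine–lithium exchange turns 18 into the 3-furyllithium 19, which adds to the vacant boron orbital of 12 to give boronate 20, so that two carbon nucleophiles of like polarity sit on one boron atom that serves as a temporary one-atom tether. NBS then transfers Br+ to the ring-B α-carbon next to the boron-bearing carbon, the secondary alkyl group shifts from boron to that adjacent ring carbon (1,2-metallate rearrangement) to give 21, and attack of succinimide anion on boron expels bromide and restores the furan in 22. The closest known reaction type is the transition-metal-free enantiospecific sp2–sp3 coupling of secondary pinacol boronic esters with lithiated furans, an aromatic relative of the Zweifel olefination. No ring is closed and no new stereocentre is created: the existing one is carried over because the migrating carbon keeps its configuration in the suprafacial 1,2-shift, so (R)-12 should give (R)-22. The step needs chemoselectivity for the anionic ring-B furan over the neutral ring-A furan and over direct bromination of the sp3 C–B carbon, which is secured by the negative charge of 20 (far higher HOMO on ring B), by the electron-rich furyl group that favours attack on the ring, and by charging NBS equimolar to 19 at −78 °C. Site selectivity inside ring B follows from the C–B σ bond, which can feed the developing positive charge only when bromine enters at the α-carbon adjacent to boron.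

Step 10
Reactants: 22 tert-butyl({4-[(2R)-2-{4-[(2-butyl-1,3-dioxolan-2-yl)methyl]furan-3-yl}heptyl]furan-3-yl}methoxy)dimethylsilane
Product: 24 (R)-bis(γ-hydroxybutenolide) (mixture of lactol regio- and stereoisomers; one regioisomer drawn), via bis-endoperoxide 23 (not isolated)
Conditions: O2, hν (visible), tetraphenylporphyrin (cat.), i-Pr2NEt, CH2Cl2, −78 °C to rt
Reagents that add atoms: dioxygen, O=O
Why: Two-fold [4+2] cycloaddition of singlet oxygen to the two electron-rich furans followed by base-induced Kornblum–DeLaMare fragmentation of each endoperoxide gives the lactols, whose isomerism is inconsequential because all converge in step 11, and the existing stereocentre is not touched.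

Step 11
Reactants: 24 (R)-bis(γ-hydroxybutenolide)
Product: 25 3-[(2R)-2-{4-[(2-butyl-1,3-dioxolan-2-yl)methyl]-2,5-dioxo-2,5-dihydrofuran-3-yl}heptyl]-4-({[tert-butyl(dimethyl)silyl]oxy}methyl)furan-2,5-dione
Conditions: Dess–Martin periodinane (excess), CH2Cl2, rt
Reagents that add atoms: none
Why: Dess–Martin oxidation of both lactols gives the two anhydride carbonyls, and a non-basic oxidant is chosen because the C–H of the stereocentre becomes vinylogously acidic once ring B is an anhydride.

Step 12
Reactants: 25 3-[(2R)-2-{4-[(2-butyl-1,3-dioxolan-2-yl)methyl]-2,5-dioxo-2,5-dihydrofuran-3-yl}heptyl]-4-({[tert-butyl(dimethyl)silyl]oxy}methyl)furan-2,5-dione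
Product: 26 3-{(2R)-2-[2,5-dioxo-4-(2-oxohexyl)-2,5-dihydrofuran-3-yl]heptyl}-4-(hydroxymethyl)furan-2,5-dione (target)
Conditions: 2 M aq. HCl, THF, rt; then concentration from toluene
Reagents that add atoms: water, O
Why: Acid-catalysed hydrolysis cleaves the primary silyl ether and the dioxolane in one operation, any ring-opened dialkylmaleic acid should reclose on dehydration, and the acidic medium does not deprotonate the stereocentre.

**Compound list**
1 | 3,4-bis(hydroxymethyl)furan | OCc1cocc1CO | starting material
2 | monosodium alkoxide of 1 | [Na+].[O-]Cc1cocc1CO | intermediate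
3 | [4-({[tert-butyl(dimethyl)silyl]oxy}methyl)furan-3-yl]methanol | CC(C)(C)[Si](C)(C)OCc1cocc1CO | intermediate
4 | {[4-(bromomethyl)furan-3-yl]methoxy}(tert-butyl)dimethylsilane | CC(C)(C)[Si](C)(C)OCc1cocc1CBr | intermediate
5 | furylmethyl pinacol boronic ester | CC(C)(C)[Si](C)(C)OCc1cocc1CB1OC(C)(C)C(C)(C)O1 | intermediate
6 | 2,4,6-triisopropylbenzoic acid | CC(C)c1cc(C(C)C)c(C(=O)O)c(C(C)C)c1 | starting material
7 | 1-bromohexane | CCCCCCBr | starting material
8 | potassium 2,4,6-triisopropylbenzoate | [K+].[O-]C(=O)c1c(C(C)C)cc(C(C)C)cc1C(C)C | intermediate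
9 | hexyl 2,4,6-triisopropylbenzoate | CCCCCCOC(=O)c1c(C(C)C)cc(C(C)C)cc1C(C)C | intermediate
10 | (S)-1-lithiohexyl 2,4,6-triisopropylbenzoate (sparteine complex) | CCCCC[C@@H](OC(=O)c1c(C(C)C)cc(C(C)C)cc1C(C)C)[Li] | intermediate
11 | lithium (S)-boronate complex from 10 and 5 | [Li+].CCCCC[C@@H](OC(=O)c1c(C(C)C)cc(C(C)C)cc1C(C)C)[B-]1(Cc2cocc2CO[Si](C)(C)C(C)(C)C)OC(C)(C)C(C)(C)O1 | intermediate
12 | (R)-secondary pinacol boronic ester (ring-A half) | CCCCC[C@H](Cc1cocc1CO[Si](C)(C)C(C)(C)C)B1OC(C)(C)C(C)(C)O1 | intermediate
13 | 3,4-dibromofuran | Brc1cocc1Br | starting material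
14 | 1,2-epoxyhexane (racemic) | CCCCC1CO1 | starting material
15 | 4-bromofuran-3-yllithium | [Li]c1cocc1Br | intermediate
16 | 1-(4-bromofuran-3-yl)hexan-2-ol (racemic) | CCCCC(O)Cc1cocc1Br | intermediate
17 | 1-(4-bromofuran-3-yl)hexan-2-one | CCCCC(=O)Cc1cocc1Br | intermediate
18 | 2-[(4-bromofuran-3-yl)methyl]-2-butyl-1,3-dioxolane (ring-B half) | CCCCC1(Cc2cocc2Br)OCCO1 | intermediate
19 | {4-[(2-butyl-1,3-dioxolan-2-yl)methyl]furan-3-yl}lithium | [Li]c1cocc1CC1(CCCC)OCCO1 | intermediate
20 | lithium (R)-furyl(sec-alkyl)boronate | [Li+].CCCCC[C@H](Cc1cocc1CO[Si](C)(C)C(C)(C)C)[B-]1(c2cocc2CC2(CCCC)OCCO2)OC(C)(C)C(C)(C)O1 | intermediate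
21 | 2-bromo-3-boryl-3-(sec-alkyl)-2,3-dihydrofuran (ring centres transient, unassigned) | CCCCC[C@H](Cc1cocc1CO[Si](C)(C)C(C)(C)C)C1(B2OC(C)(C)C(C)(C)O2)C(Br)OC=C1CC1(CCCC)OCCO1 | intermediate
22 | (R)-bis-furan | CCCCC[C@H](Cc1cocc1CO[Si](C)(C)C(C)(C)C)c1cocc1CC1(CCCC)OCCO1 | intermediate
23 | (R)-bis-endoperoxide (bridgehead centres unassigned) | CCCCC[C@H](CC1=C(CO[Si](C)(C)C(C)(C)C)C2OOC1O2)C1=C(CC2(CCCC)OCCO2)C2OOC1O2 | intermediate
24 | (R)-bis(γ-hydroxybutenolide), one of four lactol regioisomers drawn, lactol centres unassigned | CCCCC[C@H](CC1=C(CO[Si](C)(C)C(C)(C)C)C(O)OC1=O)C1=C(CC2(CCCC)OCCO2)C(O)OC1=O | intermediate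
25 | (R)-bis-anhydride, TBS ether and dioxolane | CCCCC[C@H](CC1=C(CO[Si](C)(C)C(C)(C)C)C(=O)OC1=O)C1=C(CC2(CCCC)OCCO2)C(=O)OC1=O | intermediate
26 | 3-{(2R)-2-[2,5-dioxo-4-(2-oxohexyl)-2,5-dihydrofuran-3-yl]heptyl}-4-(hydroxymethyl)furan-2,5-dione | CCCCC[C@H](CC1=C(CO)C(=O)OC1=O)C1=C(CC(=O)CCCC)C(=O)OC1=O | target

**Total step count:** 12
**Longest linear sequence:** 8 steps (1, 2, 3, 5, 9, 10, 11, 12)

**Steps most likely to fail**

**Step 9.**
- What may go wrong: boronate formation may be slow next to the ring-B side chain. Bromine may enter the neutral ring-A furan. Bromination may also occur at the sp3 carbon in place of migration.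
- Fallback: it sets out from 12 and 18 and comes back at 22, and it replaces the metal-free boronate rearrangement by palladium catalysis.
- Compound 12 is treated with KHF2 in MeOH/H2O at rt to give the potassium (R)-trifluoroborate F1; the primary alkyl silyl ether is expected to persist.
- F1 is then joined to bromide 18 in a ligand-controlled stereoretentive Suzuki–Miyaura coupling of an unactivated secondary alkyltrifluoroborate. The conditions are a Pd precatalyst with an electron-poor biarylphosphine that enforces retentive transmetalation, K2CO3, toluene/H2O, heat. This should give 22 with the same configuration.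

**Step 10.**
- What may go wrong: the two-fold photooxygenation may stall after one ring. An endoperoxide may also rearrange thermally or oligomerise before the base-induced fragmentation takes place.
- Fallback: it sets out from 22, comes back at 25, and bypasses 24 and step 11 with a polar, non-photochemical oxidation.
- Both furans are opened with NBS (two equivalents) in NaHCO3-buffered aqueous acetone at low temperature to give the (R)-bis[(Z)-enedial] F2.
- Pinnick oxidation (NaClO2, NaH2PO4, 2-methyl-2-butene, t-BuOH/H2O) takes all four aldehydes to the (R)-tetracarboxylic acid F3.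
- The two dialkylmaleic acid units of F3 should close on concentration, or on brief exposure to Ac2O, to give 25.

**Step 12.**
- What may go wrong: the long exposure to aqueous acid needed for dioxolane hydrolysis keeps the anhydrides ring-opened. This gives the liberated primary alcohol time to lactonise onto the ring-A diacid.
- Fallback: it sets out from 25 and comes back at 26. It separates the two unmaskings under conditions that never open the anhydrides.
- The dioxolane is first removed by transketalisation in dry acetone (PPTS cat., rt to 40 °C) while the alcohol is still silylated, giving the (R)-keto silyl ether bis-anhydride F4.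
- A short, cold fluoride desilylation (aq. HF, MeCN, 0 °C) then releases 26.

Further compounds
F1 | step 9 | potassium (R)-[1-(4-{[(tert-butyldimethylsilyl)oxy]methyl}furan-3-yl)heptan-2-yl]trifluoroborate | [K+].CCCCC[C@H](Cc1cocc1CO[Si](C)(C)C(C)(C)C)[B-](F)(F)F
F2 | step 10 | (R)-bis[(Z)-enedial] (tetra-aldehyde from opening of both furans) | CCCCC[C@H](C/C(C=O)=C(/C=O)CO[Si](C)(C)C(C)(C)C)/C(C=O)=C(/C=O)CC1(CCCC)OCCO1
F3 | step 10 | (R)-tetracarboxylic acid (two dialkylmaleic acid units) | CCCCC[C@H](C/C(C(=O)O)=C(/C(=O)O)CO[Si](C)(C)C(C)(C)C)/C(C(=O)O)=C(/C(=O)O)CC1(CCCC)OCCO1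
F4 | step 12 | (R)-keto silyl ether bis-anhydride | CCCCC[C@H](CC1=C(CO[Si](C)(C)C(C)(C)C)C(=O)OC1=O)C1=C(CC(=O)CCCC)C(=O)OC1=O
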